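**Retrosynthetic overview**

1. Target 18 ⇐ esterification of side-chain alcohol 16 ⇐ desilylation, Teuber oxidation and oxa-bridge opening of the bis-silylated 1,4-epoxide 13 ⇐ tethered cycloadduct 11.
2. Feature used: the ring B bonds C1–C8a and C4–C4a are the two bonds a 3-substituted furan makes across a C4a–C8a aryne of ring A. The oxygen on C8 lies within one silicon atom of the oxygen on C1' only while ring B is the folded 1,4-epoxide. In the flat naphthalene or quinone C1 sits between them, so the silylene is put on for the cycloaddition and removed before aromatisation.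
3. 11 ⇐ aryne from mixed silaketal 8 ⇐ 2-chloro-4-methoxyphenol 5 + t-Bu2Si(OTf)2 6 + (S)-carbinol 4; 4 ⇐ asymmetric allylation of furan-3-carbaldehyde 1, then cross-metathesis.
4. Ring order: ring A and the furan are bought; ring B (with the temporary eight-membered silaketal ring) closes in step 4, is aromatised in step 7 and becomes the quinone in step 8.

Key step: step 4

Assumption: locants follow the target throughout (C1–C4, C4a, C8a for ring B; C5–C8 for ring A; C1' for the carbinol carbon), and the 1,4-epoxides 11–13 are carried as whichever bridgehead diastereomer or mixture forms, because C1 and C4 become sp2 in step 7.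

**Route**

Step 1
Reactants: 1 furan-3-carbaldehyde
Product: 3 (S)-1-(furan-3-yl)but-3-en-1-ol, via borinate 2 (not isolated)
Conditions: (−)-Ipc2BOMe, allylMgBr, Et2O, 0 °C to rt; then 1, −78 °C; then 3 M NaOH, 30% H2O2, rt
Reagents that add atoms: (−)-B-allyldiisopinocampheylborane (made in the flask), C=CCB([C@@H]1C[C@@H]2C[C@H]([C@H]1C)C2(C)C)[C@@H]1C[C@@H]2C[C@H]([C@H]1C)C2(C)C
Why: Brown asymmetric allylboration through a closed chair transition state; the reagent derived from (+)-α-pinene delivers allyl to the Si face of the aryl aldehyde, which sets C1' as (S).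

Step 2
Reactants: 3 (S)-1-(furan-3-yl)but-3-en-1-ol
Product: 4 (S)-1-(furan-3-yl)-4-methylpent-3-en-1-ol
Conditions: second-generation Grubbs catalyst RuCl2(=CHPh)(PCy3)(H2IMes) (5 mol %), 2-methyl-2-butene/CH2Cl2, rt to 35 °C
Reagents that add atoms: 2-methyl-2-butene, CC=C(C)C
Why: Olefin cross-metathesis of the terminal alkene with excess 2-methyl-2-butene should give the trisubstituted alkene with loss of propene, the free hydroxyl and the furan being tolerated and C1' untouched.

Step 3
Reactants: 5 2-chloro-4-methoxyphenol; 6 di-tert-butylsilyl bis(trifluoromethanesulfonate); 4 (S)-1-(furan-3-yl)-4-methylpent-3-en-1-ol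
Product: 8 di-tert-butyl(2-chloro-4-methoxyphenoxy)[(1S)-1-(furan-3-yl)-4-methylpent-3-enyloxy]silane, via silyl triflate 7 (not isolated)
Conditions: 6, 2,6-lutidine, CH2Cl2, −78 to 0 °C (5 added slowly); then 4, DMAP (cat.), 0 °C to rt
Reagents that add atoms: none
Why: O-Silylation with a silyl bis-triflate: the phenol displaces the first triflate at low temperature and the hindered aryloxysilyl triflate then silylates the secondary carbinol on warming, the tert-butyl groups suppressing double arylation and C1' keeping its configuration because only O–H bonds react.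

Step 4
Reactants: 8 di-tert-butyl(2-chloro-4-methoxyphenoxy)[(1S)-1-(furan-3-yl)-4-methylpent-3-enyloxy]silane
Product: 11 5-methoxy-1,4-epoxy-1,4-dihydronaphthalene whose O8 is joined through Si(t-Bu)2 to O1' of the (1S)-4-methylpent-3-enyl chain on C2, via aryllithium 9 (not isolated), via aryne 10 (not isolated)
Conditions: s-BuLi (1.2 equiv), THF (0.01 M), −95 °C; then warm to −20 °C
Reagents that add atoms: none
Why: s-BuLi removes the ring hydrogen flanked by chlorine and methoxyl, the kinetically most acidic site at −95 °C and ahead of the furan α-hydrogens, and aryllithium 9 loses LiCl on warming to give aryne 10 across C4a–C8a. The tethered furan adds across the in-plane aryne π bond in a concerted, asynchronous [4+2], furan C2 bonding to C8a and furan C5 to C4a; the closest known reaction type is the silicon-tethered intramolecular benzyne–furan Diels–Alder reaction of ortho-lithiated chloroarenes. Ring B closes as a six-membered carbocycle by the cycloaddition, and the temporary eight-membered ring C8–O–Si–O–C1'–C2–C1–C8a closes with it, which is possible because C1 is sp3 and the C2=C3 bridge is folded out of the arene plane. The bridgehead stereocentres C1 and C4 are set together, their sense relative to C1' following from the furan face the tether presents, and they need no control because both become sp2 in step 7, while C1' is a spectator. The selectivity that matters is orientation, since the two oxygen-flanked aryne carbons are electronically alike and a 3-alkylfuran is hardly polarised: the short O–Si–O link can be spanned only when furan C2 meets C8a, and high dilution keeps the aryne away from s-BuLi and from 9.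

Step 5
Reactants: 11 silylene-bridged cycloadduct
Product: 12 8-hydroxy-2-[(1S)-1-hydroxy-4-methylpent-3-enyl]-5-methoxy-1,4-epoxy-1,4-dihydronaphthalene
Conditions: HF·pyridine, pyridine, THF, 0 °C to rt; used at once
Reagents that add atoms: none
Why: Fluoride cleavage of both Si–O bonds (silyl ether deprotection) should be easy because the eight-membered silaketal is strained and phenoxide is a good leaving group, and it has to precede aromatisation because a planar naphthalene cannot hold O8 and O1' within reach of one silicon.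

Step 6
Reactants: 12 8-hydroxy-2-[(1S)-1-hydroxy-4-methylpent-3-enyl]-5-methoxy-1,4-epoxy-1,4-dihydronaphthalene
Product: 13 8-(tert-butyldimethylsilyloxy)-2-[(1S)-1-(tert-butyldimethylsilyloxy)-4-methylpent-3-enyl]-5-methoxy-1,4-epoxy-1,4-dihydronaphthalene
Conditions: TBSCl (3 equiv), imidazole, DMAP (cat.), DMF, rt
Reagents that add atoms: tert-butyldimethylsilyl chloride, CC(C)(C)[Si](C)(C)Cl
Why: Standard silylation caps the phenol and the secondary alcohol, so that after aromatisation the only free hydroxyl is the new ring B naphthol and ring A, a para-methoxyphenol when unmasked, is shielded from the oxidant.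

Step 7
Reactants: 13 bis-silylated 1,4-epoxide
Product: 14 8-(tert-butyldimethylsilyloxy)-2-[(1S)-1-(tert-butyldimethylsilyloxy)-4-methylpent-3-enyl]-5-methoxynaphthalen-1-ol
Conditions: TFA (0.2 equiv), CH2Cl2, 0 °C; crude product used directly
Reagents that add atoms: none
Why: Acid-catalysed isomerisation of a 1,4-epoxy-1,4-dihydronaphthalene to a naphthol: ionisation of the C4–O bond gives an allyl/benzyl cation stabilised by the ortho methoxyl and the C2 substituent, and a 1,2-hydride shift from C1 followed by enolisation aromatises ring B and removes both bridgehead stereocentres (any regioisomeric 4-naphthol would give the same quinone in step 8).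

Step 8
Reactants: 14 naphthol
Product: 15 8-(tert-butyldimethylsilyloxy)-2-[(1S)-1-(tert-butyldimethylsilyloxy)-4-methylpent-3-enyl]-5-methoxynaphthalene-1,4-dione
Conditions: (KSO3)2NO (2.5 equiv), aq. KH2PO4, acetone, 0 °C to rt
Reagents that add atoms: potassium nitrosodisulfonate (Fremy's salt), [K+].[K+].[O]N(S(=O)(=O)[O-])S(=O)(=O)[O-]
Why: Teuber oxidation: the nitroxyl abstracts the naphthol hydrogen, a second equivalent couples at the free para carbon C4 and loss of HN(SO3K)2 gives the 1,4-quinone, while ring A carries no free hydroxyl and should be left alone.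

Step 9
Reactants: 15 bis-silylated quinone
Product: 16 8-hydroxy-2-[(1S)-1-hydroxy-4-methylpent-3-enyl]-5-methoxynaphthalene-1,4-dione
Conditions: HF·pyridine, pyridine, THF, 0 °C to rt
Reagents that add atoms: none
Why: Fluoride desilylation of the secondary and the peri aryl silyl ethers under buffered, non-basic conditions that the quinone, the trisubstituted alkene and the C1' stereocentre should tolerate.

Step 10
Reactants: 16 8-hydroxy-2-[(1S)-1-hydroxy-4-methylpent-3-enyl]-5-methoxynaphthalene-1,4-dione; 17 3-methylbut-2-enoic acid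
Product: 18 (1S)-1-(8-hydroxy-5-methoxy-1,4-dioxo-1,4-dihydronaphthalen-2-yl)-4-methylpent-3-enyl 3-methylbut-2-enoate
Conditions: DCC, DMAP (cat.), CH2Cl2, 0 °C
Reagents that add atoms: none
Why: Steglich esterification acylates the side-chain alcohol while the C8 hydroxyl, hydrogen-bonded to the C1 carbonyl, stays free as is usual for alkannin-type naphthoquinones, and the C1'–O bond is not broken, so the (S) configuration is kept.

**Compound list**

1 | furan-3-carbaldehyde | O=Cc1ccoc1 | starting material
2 | (S)-1-(furan-3-yl)but-3-enyl diisopinocampheylborinate (not isolated) | C=CC[C@H](OB([C@@H]1C[C@@H]2C[C@H]([C@H]1C)C2(C)C)[C@@H]1C[C@@H]2C[C@H]([C@H]1C)C2(C)C)c1ccoc1 | intermediate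
3 | (S)-1-(furan-3-yl)but-3-en-1-ol | C=CC[C@H](O)c1ccoc1 | intermediate
4 | (S)-1-(furan-3-yl)-4-methylpent-3-en-1-ol | CC(C)=CC[C@H](O)c1ccoc1 | intermediate
5 | 2-chloro-4-methoxyphenol | COc1ccc(O)c(Cl)c1 | starting material
6 | di-tert-butylsilyl bis(trifluoromethanesulfonate) | CC(C)(C)[Si](OS(=O)(=O)C(F)(F)F)(OS(=O)(=O)C(F)(F)F)C(C)(C)C | starting material
7 | di-tert-butyl(2-chloro-4-methoxyphenoxy)silyl trifluoromethanesulfonate (not isolated) | COc1ccc(O[Si](OS(=O)(=O)C(F)(F)F)(C(C)(C)C)C(C)(C)C)c(Cl)c1 | intermediate
8 | di-tert-butyl(2-chloro-4-methoxyphenoxy)[(1S)-1-(furan-3-yl)-4-methylpent-3-enyloxy]silane | COc1ccc(O[Si](C(C)(C)C)(C(C)(C)C)O[C@@H](CC=C(C)C)c2ccoc2)c(Cl)c1 | intermediate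
9 | 3-lithio derivative of 8, lithium between chlorine and methoxyl (not isolated) | COc1ccc(O[Si](C(C)(C)C)(C(C)(C)C)O[C@@H](CC=C(C)C)c2ccoc2)c(Cl)c1[Li] | intermediate
10 | C4a–C8a aryne from 9, (S) at C1' (not isolated) | COC1=CC=C(O[Si](C(C)(C)C)(C(C)(C)C)O[C@@H](CC=C(C)C)c2ccoc2)C#C1 | intermediate
11 | 5-methoxy-1,4-epoxy-1,4-dihydronaphthalene with O8 and O1' joined by Si(t-Bu)2, (S) at C1', bridgeheads C1/C4 not assigned | COc1ccc2O[Si](C(C)(C)C)(C(C)(C)C)O[C@@H](CC=C(C)C)C3=CC4OC3c2c14 | intermediate
12 | 8-hydroxy-2-[(1S)-1-hydroxy-4-methylpent-3-enyl]-5-methoxy-1,4-epoxy-1,4-dihydronaphthalene, bridgeheads not assigned | COc1ccc(O)c2c1C1C=C([C@@H](O)CC=C(C)C)C2O1 | intermediate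
13 | 8-(tert-butyldimethylsilyloxy)-2-[(1S)-1-(tert-butyldimethylsilyloxy)-4-methylpent-3-enyl]-5-methoxy-1,4-epoxy-1,4-dihydronaphthalene, bridgeheads not assigned | COc1ccc(O[Si](C)(C)C(C)(C)C)c2c1C1C=C([C@@H](O[Si](C)(C)C(C)(C)C)CC=C(C)C)C2O1 | intermediate
14 | 8-(tert-butyldimethylsilyloxy)-2-[(1S)-1-(tert-butyldimethylsilyloxy)-4-methylpent-3-enyl]-5-methoxynaphthalen-1-ol | COc1ccc(O[Si](C)(C)C(C)(C)C)c2c(O)c([C@@H](O[Si](C)(C)C(C)(C)C)CC=C(C)C)ccc12 | intermediate
15 | 8-(tert-butyldimethylsilyloxy)-2-[(1S)-1-(tert-butyldimethylsilyloxy)-4-methylpent-3-enyl]-5-methoxynaphthalene-1,4-dione | COc1ccc(O[Si](C)(C)C(C)(C)C)c2c1C(=O)C=C([C@@H](O[Si](C)(C)C(C)(C)C)CC=C(C)C)C2=O | intermediate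
16 | 8-hydroxy-2-[(1S)-1-hydroxy-4-methylpent-3-enyl]-5-methoxynaphthalene-1,4-dione | COc1ccc(O)c2c1C(=O)C=C([C@@H](O)CC=C(C)C)C2=O | intermediate
17 | 3-methylbut-2-enoic acid | CC(C)=CC(=O)O | starting material
18 | (1S)-1-(8-hydroxy-5-methoxy-1,4-dioxo-1,4-dihydronaphthalen-2-yl)-4-methylpent-3-enyl 3-methylbut-2-enoate | COc1ccc(O)c2c1C(=O)C=C([C@H](CC=C(C)C)OC(=O)C=C(C)C)C2=O | target

**Step count**

Total steps: 10. Longest linear sequence: 10 steps (1 to 18); 5, 6 and 17 enter as bought materials.

**Steps most likely to fail**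

Step 4. The O–Si–O link may be too short for the furan to reach the aryne without serious angle strain. The aryne would then be consumed by addition of s-BuLi or of aryllithium 9, and lithiation at a furan α-position could divert base. The fallback is the untethered, intermolecular benzyne–furan Diels–Alder reaction; it sets out from 4 and 5 and comes back at 13. Phenol 5 is silylated (TBSCl, imidazole) to tert-butyl(2-chloro-4-methoxyphenoxy)dimethylsilane F1, and carbinol 4 likewise to its tert-butyldimethylsilyl ether F2. F1 alone is lithiated with s-BuLi at −95 °C, with no furan present, to aryllithium F3. F2 (2–3 equiv) is added and the mixture warmed, so that aryne F4 is trapped by the furan. Without the tether both orientations should form in comparable amounts, and 13 would be separated by chromatography from its regioisomer F5, which carries the side chain on C3. Steps 3, 5 and 6 are then not needed.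

Step 3. The second displacement at the hindered aryloxysilyl triflate 7 may be slow compared with scrambling to symmetrical silanes, and triflate salts may ionise the furyl carbinol. The fallback makes the two Si–O bonds in separate events through a hydrosilane; it sets out from 5 and comes back at 8. Phenol 5 with di-tert-butylchlorosilane and imidazole in DMF gives di-tert-butyl(2-chloro-4-methoxyphenoxy)silane F6. NBS in CH2Cl2 at 0 °C turns its Si–H bond into Si–Br, giving bromo-di-tert-butyl(2-chloro-4-methoxyphenoxy)silane F7. Carbinol 4 with imidazole and DMAP is then added to F7 to give 8.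

Step 8. The C8 silyl group may shift to the neighbouring peri hydroxyl at C1 before oxidation, which would free the para-methoxyphenol of ring A and let the nitroxyl attack there. Hydrogen abstraction from the doubly flanked naphthol may also be slow. The fallback uses a peri cap that does not migrate; it sets out from 12 and comes back at 16. TIPSCl and imidazole in DMF silylate only the phenol of 12, giving 2-[(1S)-1-hydroxy-4-methylpent-3-enyl]-5-methoxy-8-(triisopropylsilyloxy)-1,4-epoxy-1,4-dihydronaphthalene F8. TBSCl and imidazole then cap the carbinol to give the mixed silyl ether F9. TFA as in step 7 gives 2-[(1S)-1-(tert-butyldimethylsilyloxy)-4-methylpent-3-enyl]-5-methoxy-8-(triisopropylsilyloxy)naphthalen-1-ol F10, and Teuber oxidation gives the corresponding naphthalene-1,4-dione F11. HF·pyridine removes both silyl groups from F11 to give 16.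

**Further compounds**

F1 | step 4 | tert-butyl(2-chloro-4-methoxyphenoxy)dimethylsilane | COc1ccc(O[Si](C)(C)C(C)(C)C)c(Cl)c1
F2 | step 4 | tert-butyl[(1S)-1-(furan-3-yl)-4-methylpent-3-enyloxy]dimethylsilane | CC(C)=CC[C@H](O[Si](C)(C)C(C)(C)C)c1ccoc1
F3 | step 4 | 3-lithio derivative of F1 | COc1ccc(O[Si](C)(C)C(C)(C)C)c(Cl)c1[Li]
F4 | step 4 | 3-(tert-butyldimethylsilyloxy)-6-methoxybenzyne | COC1=CC=C(O[Si](C)(C)C(C)(C)C)C#C1
F5 | step 4 | regioisomer of 13 with the (1S) side chain on C3 | COc1ccc(O[Si](C)(C)C(C)(C)C)c2c1C1OC2C=C1[C@@H](O[Si](C)(C)C(C)(C)C)CC=C(C)C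
F6 | step 3 | di-tert-butyl(2-chloro-4-methoxyphenoxy)silane | COc1ccc(O[SiH](C(C)(C)C)C(C)(C)C)c(Cl)c1
F7 | step 3 | bromo-di-tert-butyl(2-chloro-4-methoxyphenoxy)silane | COc1ccc(O[Si](Br)(C(C)(C)C)C(C)(C)C)c(Cl)c1
F8 | step 8 | 2-[(1S)-1-hydroxy-4-methylpent-3-enyl]-5-methoxy-8-(triisopropylsilyloxy)-1,4-epoxy-1,4-dihydronaphthalene | COc1ccc(O[Si](C(C)C)(C(C)C)C(C)C)c2c1C1C=C([C@@H](O)CC=C(C)C)C2O1
F9 | step 8 | 2-[(1S)-1-(tert-butyldimethylsilyloxy)-4-methylpent-3-enyl]-5-methoxy-8-(triisopropylsilyloxy)-1,4-epoxy-1,4-dihydronaphthalene | COc1ccc(O[Si](C(C)C)(C(C)C)C(C)C)c2c1C1C=C([C@@H](O[Si](C)(C)C(C)(C)C)CC=C(C)C)C2O1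
F10 | step 8 | 2-[(1S)-1-(tert-butyldimethylsilyloxy)-4-methylpent-3-enyl]-5-methoxy-8-(triisopropylsilyloxy)naphthalen-1-ol | COc1ccc(O[Si](C(C)C)(C(C)C)C(C)C)c2c(O)c([C@@H](O[Si](C)(C)C(C)(C)C)CC=C(C)C)ccc12
F11 | step 8 | 2-[(1S)-1-(tert-butyldimethylsilyloxy)-4-methylpent-3-enyl]-5-methoxy-8-(triisopropylsilyloxy)naphthalene-1,4-dione | COc1ccc(O[Si](C(C)C)(C(C)C)C(C)C)c2c1C(=O)C=C([C@@H](O[Si](C)(C)C(C)(C)C)CC=C(C)C)C2=O
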